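Ring A is numbered C1 (OMe), C2 (H), C3 to C5 (Br) and C6 (oxygen to ring B). Everything rests on trading the C1–O bond for a C1–CHO bond. A formyl group on C1 lies ortho to C6 and meta to the bromines on C3 and C5, so a simple 2-fluorobenzaldehyde that already holds both bromines can be joined to 2,4-dibromophenol at C6 by SNAr. One peracid oxidation of the resulting aldehyde 3, 3,5-dibromo-2-(2,4-dibromophenoxy)benzaldehyde, then moves C1 from carbon to oxygen and gives the phenol formate 6. Formate cleavage with O-methylation, and bromination at C4 para to the new methoxy group, complete the target.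

Key step: step 2

Remark: the target is achiral, so no stereocenter has to be set; compounds 1, 2, 4, 7 and 10 are taken as commercial, and ring B carries primed locants (C1' on oxygen, Br on C2' and C4').

Step 1
Reactants: 1 3,5-dibromo-2-fluorobenzaldehyde; 2 2,4-dibromophenol
Product: 3 3,5-dibromo-2-(2,4-dibromophenoxy)benzaldehyde
Conditions: K2CO3 (1.5 equiv), DMAc, 100 °C, N2
Reagents that add atoms: none
Why: Nucleophilic aromatic substitution (SNAr) by addition–elimination should take place at C6 only, because the ortho formyl group takes up the negative charge of the phenoxide adduct and fluoride is the best leaving group, while both bromines are meta to the formyl group and unactivated.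

Step 2
Reactants: 3 3,5-dibromo-2-(2,4-dibromophenoxy)benzaldehyde; 4 3-chloroperbenzoic acid (mCPBA)
Product: 6 3,5-dibromo-2-(2,4-dibromophenoxy)phenyl formate, via Criegee peroxyhemiacetal 5 (not isolated)
Conditions: mCPBA (2 equiv, dried), CH2Cl2, 40 °C; aq. Na2SO3, then brief cold aq. NaHCO3 wash
Reagents that add atoms: 3-chloroperbenzoic acid (mCPBA), O=C(OO)c1cccc(Cl)c1
Why: Baeyer–Villiger oxidation of an aryl aldehyde (Dakin-type): the peracid adds to the formyl carbon to give the Criegee peroxyhemiacetal 5, and ring carbon C1 then shifts from that carbon to the adjacent peroxide oxygen as 3-chlorobenzoate leaves, which forms the C1–O bond of formate 6. The closest known reaction type is the peracid oxidation of ortho-alkoxy and ortho-aryloxy benzaldehydes to phenol formates. No ring closes and no stereocenter remains in the product. The step needs aryl migration to win over hydride migration, which would end at the benzoic acid; what secures it is the lone pair of the ether oxygen on C6, ortho to the migrating carbon, which stabilises the positive charge that builds up on ring A during the shift. The aryl bromides and the diaryl ether are inert to the peracid.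

Step 3
Reactants: 6 3,5-dibromo-2-(2,4-dibromophenoxy)phenyl formate; 7 iodomethane
Product: 9 1,5-dibromo-2-(2,4-dibromophenoxy)-3-methoxybenzene, via phenol 8 (not isolated)
Conditions: K2CO3 (3 equiv), MeOH (5 equiv), acetone, rt; then MeI (2 equiv), 45 °C
Reagents that add atoms: iodomethane, CI
Why: Base-mediated transesterification of the very labile aryl formate with methanol frees the phenoxide of 8, which is then O-methylated by iodomethane in a Williamson ether synthesis, conditions that leave the aryl bromides and the diaryl ether untouched.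

Step 4
Reactants: 9 1,5-dibromo-2-(2,4-dibromophenoxy)-3-methoxybenzene; 10 bromine
Product: 11 1,2,3-tribromo-4-(2,4-dibromophenoxy)-5-methoxybenzene
Conditions: Br2 (1.05 equiv), AcOH, 20–40 °C, dark
Reagents that add atoms: bromine, BrBr
Why: Electrophilic aromatic bromination should go to C4 because the C1 methoxy group is the only donor conjugated with a free carbon of ring A and directs para, the ortho carbon C2 being screened by the O-methyl group that turns away from the C6 aryloxy group, while ring B is less reactive since its free ortho carbon is meta to both of its bromines.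

Compound list
1 | 3,5-dibromo-2-fluorobenzaldehyde | O=Cc1cc(Br)cc(Br)c1F | starting material
2 | 2,4-dibromophenol | Oc1ccc(Br)cc1Br | starting material
3 | 3,5-dibromo-2-(2,4-dibromophenoxy)benzaldehyde | O=Cc1cc(Br)cc(Br)c1Oc1ccc(Br)cc1Br | intermediate
4 | 3-chloroperbenzoic acid (mCPBA) | O=C(OO)c1cccc(Cl)c1 | starting material
5 | [3,5-dibromo-2-(2,4-dibromophenoxy)phenyl](hydroxy)methyl 3-chloroperbenzoate (Criegee peroxyhemiacetal, racemic, transient) | OC(OOC(=O)c1cccc(Cl)c1)c1cc(Br)cc(Br)c1Oc1ccc(Br)cc1Br | intermediate
6 | 3,5-dibromo-2-(2,4-dibromophenoxy)phenyl formate | O=COc1cc(Br)cc(Br)c1Oc1ccc(Br)cc1Br | intermediate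
7 | iodomethane | CI | starting material
8 | 3,5-dibromo-2-(2,4-dibromophenoxy)phenol (present as its potassium phenoxide) | Oc1cc(Br)cc(Br)c1Oc1ccc(Br)cc1Br | intermediate
9 | 1,5-dibromo-2-(2,4-dibromophenoxy)-3-methoxybenzene | COc1cc(Br)cc(Br)c1Oc1ccc(Br)cc1Br | intermediate
10 | bromine | BrBr | starting material
11 | 1,2,3-tribromo-4-(2,4-dibromophenoxy)-5-methoxybenzene | COc1cc(Br)c(Br)c(Br)c1Oc1ccc(Br)cc1Br | target

Total steps: 4. Longest linear sequence: 4 steps (1 → 3 → 6 → 9 → 11).

Steps most likely to fail

1. Step 2. The risk is hydride migration instead of aryl migration in the Criegee adduct, since the two meta bromines lower the migratory aptitude of ring A and the twisted ether oxygen donates only weakly. The aldehyde would then be oxidised to the acid level without the carbon-to-oxygen exchange. The fallback sets out from aldehyde 3 and comes back at phenol 8. MeMgBr (THF, −78 °C) should add to the formyl group to give racemic 1-[3,5-dibromo-2-(2,4-dibromophenoxy)phenyl]ethanol F1, and Dess–Martin periodinane (CH2Cl2, rt) should oxidise it to 1-[3,5-dibromo-2-(2,4-dibromophenoxy)phenyl]ethanone F2. Trifluoroperacetic acid (urea–H2O2, (CF3CO)2O, Na2HPO4, CH2Cl2, 0 °C to rt) should then take F2, through the Criegee adduct 1-[3,5-dibromo-2-(2,4-dibromophenoxy)phenyl]-1-hydroxyethyl trifluoroperacetate F3, to 3,5-dibromo-2-(2,4-dibromophenoxy)phenyl acetate F4. A methyl ketone has no hydride to lose, and aryl migrates in preference to methyl even on electron-poor rings. F4 takes the place of 6 in step 3, where methanolysis releases phenol 8.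

2. Step 4. The risk is loss of positional control in the bromination: attack at C2 ortho to the methoxy group, attack at the free ortho carbon of ring B, or a second bromination, giving isomers that are hard to separate. The fallback sets out from 2,4-dibromophenol 2 and comes back at target 11; it brings the C4 bromine in with the aldehyde, so no late bromination is needed. Bought 4-bromo-2-fluorobenzaldehyde F5 is brominated twice with NBS in conc. H2SO4 (60 °C), through 4,5-dibromo-2-fluorobenzaldehyde F6, to 3,4,5-tribromo-2-fluorobenzaldehyde F7. In this substrate the formyl group (meta), the fluorine (ortho and para) and the bromine (ortho) all direct to the same two carbons. SNAr with 2 (K2CO3, DMAc, 100 °C) should give 3,4,5-tribromo-2-(2,4-dibromophenoxy)benzaldehyde F8, since fluoride ortho to the formyl group leaves far faster than the flanked bromine para to it. mCPBA as in step 2 should lead, through the Criegee adduct [3,4,5-tribromo-2-(2,4-dibromophenoxy)phenyl](hydroxy)methyl 3-chloroperbenzoate F9, to 3,4,5-tribromo-2-(2,4-dibromophenoxy)phenyl formate F10. The conditions of step 3 should then give, through 3,4,5-tribromo-2-(2,4-dibromophenoxy)phenol F11, the target 11. The price is a harder aryl migration on a ring with three bromines.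

3. Step 1. The risk is base-induced loss of the aldehyde (Cannizzaro disproportionation, or displacement of fluoride by amine from solvent breakdown) outrunning the slow attack of a weakly nucleophilic, ortho-hindered phenoxide. The fallback sets out from 1 and comes back at aldehyde 3. NH2OH·HCl and HCO2Na in HCO2H at reflux should convert 1, through (E)-3,5-dibromo-2-fluorobenzaldehyde oxime F12, into 3,5-dibromo-2-fluorobenzonitrile F13. Its cyano group activates the C–F bond about as well as formyl does, is slimmer, and survives hot carbonate. SNAr with 2 (K2CO3, DMAc, 120 °C) should give 3,5-dibromo-2-(2,4-dibromophenoxy)benzonitrile F14. Diisobutylaluminium hydride (i-Bu2AlH, toluene, −78 °C) should stop at the aldimine 1-[3,5-dibromo-2-(2,4-dibromophenoxy)phenyl]methanimine F15 (aluminium-bound in the flask), and aqueous HCl hydrolyses it to aldehyde 3.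

Further compounds
F1 | step 2 | 1-[3,5-dibromo-2-(2,4-dibromophenoxy)phenyl]ethanol (racemic) | CC(O)c1cc(Br)cc(Br)c1Oc1ccc(Br)cc1Br
F2 | step 2 | 1-[3,5-dibromo-2-(2,4-dibromophenoxy)phenyl]ethanone | CC(=O)c1cc(Br)cc(Br)c1Oc1ccc(Br)cc1Br
F3 | step 2 | 1-[3,5-dibromo-2-(2,4-dibromophenoxy)phenyl]-1-hydroxyethyl trifluoroperacetate (racemic, transient) | CC(O)(OOC(=O)C(F)(F)F)c1cc(Br)cc(Br)c1Oc1ccc(Br)cc1Br
F4 | step 2 | 3,5-dibromo-2-(2,4-dibromophenoxy)phenyl acetate | CC(=O)Oc1cc(Br)cc(Br)c1Oc1ccc(Br)cc1Br
F5 | step 4 | 4-bromo-2-fluorobenzaldehyde (bought) | O=Cc1ccc(Br)cc1F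
F6 | step 4 | 4,5-dibromo-2-fluorobenzaldehyde | O=Cc1cc(Br)c(Br)cc1F
F7 | step 4 | 3,4,5-tribromo-2-fluorobenzaldehyde | O=Cc1cc(Br)c(Br)c(Br)c1F
F8 | step 4 | 3,4,5-tribromo-2-(2,4-dibromophenoxy)benzaldehyde | O=Cc1cc(Br)c(Br)c(Br)c1Oc1ccc(Br)cc1Br
F9 | step 4 | [3,4,5-tribromo-2-(2,4-dibromophenoxy)phenyl](hydroxy)methyl 3-chloroperbenzoate (racemic, transient) | OC(OOC(=O)c1cccc(Cl)c1)c1cc(Br)c(Br)c(Br)c1Oc1ccc(Br)cc1Br
F10 | step 4 | 3,4,5-tribromo-2-(2,4-dibromophenoxy)phenyl formate | O=COc1cc(Br)c(Br)c(Br)c1Oc1ccc(Br)cc1Br
F11 | step 4 | 3,4,5-tribromo-2-(2,4-dibromophenoxy)phenol | Oc1cc(Br)c(Br)c(Br)c1Oc1ccc(Br)cc1Br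
F12 | step 1 | (E)-3,5-dibromo-2-fluorobenzaldehyde oxime | O/N=C/c1cc(Br)cc(Br)c1F
F13 | step 1 | 3,5-dibromo-2-fluorobenzonitrile | N#Cc1cc(Br)cc(Br)c1F
F14 | step 1 | 3,5-dibromo-2-(2,4-dibromophenoxy)benzonitrile | N#Cc1cc(Br)cc(Br)c1Oc1ccc(Br)cc1Br
F15 | step 1 | 1-[3,5-dibromo-2-(2,4-dibromophenoxy)phenyl]methanimine | N=Cc1cc(Br)cc(Br)c1Oc1ccc(Br)cc1Br
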